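Readings and results were computed for an exercise, and the scatter is random.

**Cross time.** Litres per mole per minute, multiplied by a concentration, give a rate per minute, and the reciprocal of that rate is a time. Starting material joins second substrate to give cross product, and joins partner to give target; partner also consumes second substrate, giving second product.

| flask | starting material | partner | second substrate | remark | time |
|---|---|---|---|---|---|
| dusk | 0.050 M | 1.1 equiv | 1 equiv | run made earlier |  |
| autumn | 0.034 M | 1.1 equiv | 1 equiv | run made earlier |  |
| summer | 0.075 M | 1.1 equiv | 1 equiv | run made earlier |  |
| epsilon | 0.050 M (fed, over 80 min) | 1.10 equiv | 1.00 equiv | all else is in the flask from the start; the feed brings no volume worth counting | 2.0 h |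
| delta | 0.050 M | 1.10 equiv | 1.00 equiv | everything together at the start | 2.0 h |
| theta | 0.050 M | 1.10 equiv | 1.00 equiv (fed, over 80 min) | all else is in the flask from the start; the feed brings no volume worth counting | 2.0 h |

- dusk (time / min: cross product / %, target / %): 4.00: 4.1, 8.8; 12.0: 9.5, 18.8; 20.0: 13.0, 25.4; 30.0: 16.3, 30.1; 40.0: 18.1, 33.7; 60.0: 21.3, 36.5; 80.0: 24.3, 36.5
- autumn (time / min: cross product / %, target / %): 8.00: 4.7, 11.3; 12.0: 7.4, 13.8; 20.0: 10.4, 20.6; 25.0: 12.0, 23.2; 40.0: 15.6, 28.7; 60.0: 18.6, 31.9; 90.0: 22.4, 35.1
- summer (time / min: cross product / %, target / %): 8.00: 9.2, 19.2; 12.0: 12.2, 24.0; 20.0: 15.4, 31.0; 25.0: 18.7, 32.8; 40.0: 22.5, 38.1; 60.0: 25.3, 39.4; 90.0: 28.0, 39.1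

(readings scatter by 0.5 percentage points)

- what is said of target includes idle adduct
- reactions considered so far: starting material + partner -> target; partner + target <-> idle adduct; second substrate + partner -> second product; target <-> isomer of the product; starting material + second substrate -> cross product; partner -> decomposition product

- which flask leads in amount of cross product, in percent of the starting material charged ("all alike" within 1.5 percentage points) (epsilon / delta / theta / all alike)
- how much cross product is there at the end, in percent of the starting material charged: epsilon
- how much cross product is there at the end, in percent of the starting material charged: delta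
- how much cross product is there at the end, in percent of the starting material charged: theta

Summer makes 9.2% cross product at 8.00 min and autumn 4.7%, a ratio of 1.96 against 2.21 in concentration, so the pace follows concentration, as a bimolecular step does. Dusk has delta's recipe, and its first reading gives 97.6 min as τ_X, the cross time: the minutes in which cross product would reach the whole charge if both reactants stayed as charged. With a and b the amounts of starting material and second substrate as fractions of that charge, cross product grows by a·b/τ_X per minute. Target's reading gives likewise τ_P = 45.5 min. Both carry the scatter.

**The ledger.** At 80.0 min, dusk's charge of starting material stands as 36.5% target and 24.3% cross product, and the books close on 39.2% still starting material or unread isomer. Target reads 36.5% at 60.0 min and again at 80.0 min. Cross product gains 18.1% up to 40.0 min and less, 6.2 percentage points, in the equal span up to 80.0 min. Assuming that the next equal span shrinks by the same ratio, delta stands near 26.4% at 2.0 h.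

**Fed flasks.** In epsilon, a climbs with the feed while b falls. Assuming partner removes second substrate hyperbolically on τ_P, the feed spans 1.76 such times and the mean a·b is 0.240. Theta swaps the roles and gives the same sum. Over 80 min, either fed flask then makes 19.7%, less than dusk's 24.3%, so this reckoning puts delta ahead.

**The forecast.** It names delta, with 26% for epsilon, 27.5% for delta and 24.5% for theta: “The differences are small, but delta leads narrowly.” Its delta lies above the 26.4% reckoned here.

**The result.** Cross product ends at 27.4% in delta, 18.5% in theta and 16.5% in epsilon, so delta leads.

    starting material + partner → target (k = 0.470 L mol⁻¹ min⁻¹)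
    partner + target ⇌ idle adduct, settled at all times (K = 8.50 L mol⁻¹)
    second substrate + partner → second product (k = 0.580 L mol⁻¹ min⁻¹)
    target ⇌ isomer of the product (K = 2.60, k = 0.00300 min⁻¹)
    starting material + second substrate → cross product (k = 0.230 L mol⁻¹ min⁻¹)
    partner → decomposition product (k = 2.10 × 10⁻⁵ min⁻¹)

At the end of its feed, epsilon holds starting material at 64.7% of the charge and second substrate at 23.1% of its own. At 2.00 h, its 52.3% and 15.2% multiply τ_X, read from dusk as 97.6 min, by 12.6. The neighbour charged with second substrate at 4.00 equiv keeps 52.2% of that larger charge beside 14.0% starting material at 2.00 h, which multiplies τ_X by 3.43, and that neighbour holds 83.7% cross product.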